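## Structural features

The target is a 3,3''-biflavanone. A liquiritigenin unit (chroman-4-one with 7-OH, 4-hydroxyphenyl on C2) and a naringenin unit (chroman-4-one with 5''- and 7''-OH, 4-hydroxyphenyl on C2'') are joined by the single bond C3–C3''. The four stereocentres C2, C3, C3'' and C2'' stand in a row, (2S,3R,3''R,2''S), and on each pyranone ring the aryl group and the inter-unit bond are trans. C4(=O)–C3–C3''–C4''(=O) is a 1,4-diketone, so C3 and C3'' are enolisable and can be equilibrated. C2 and C2'' are benzylic aryl-ether carbons β to a ketone; their configuration can only be lost, by retro-oxa-Michael ring opening under base or by ionisation under acid, and a free para-hydroxyl on the 2-aryl group makes both easier. Five phenols have to be masked, and benzyl ethers allow a neutral last step. The real difficulty is the crowded C3–C3'' junction between two different halves, together with the absolute configuration at C2 and C2''. The feature used is that C4 and C4'' are each a carbonyl carbon between an aromatic carbon (C4a, C4a'') and C3 or C3''. With C3 and C3'' as the two carbons of an alkyne, both carbonyls can come from carbon monoxide and ring C of each half can be closed in one operation, with O1–C2 and O1''–C2'' already in place.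

## Logic of the disconnections

17 to 16: the five O–CH2Ph bonds are cut. The gain is that all phenols stay masked until the skeleton and all stereocentres are complete. The forward step must cleave aryl benzyl ethers without touching the benzylic C2–O1 and C2''–O1'' bonds or the ketones.

16 to 14 (through 15): the C3–H and C3''–H bonds are removed to give the C3=C3'' ene-dione. This deletes the two stereocentres that can be set under thermodynamic control. The forward step must reduce the double bond without expelling the aryloxide at C2 or C2'', and the equilibration must stop at enolisation of C3 and C3''.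

14 to 13: four C–C bonds are cut, C4a''–C4'', C4''–C3'', C3–C4 and C4–C4a, and both carbonyl carbons leave as CO. Both pyranone rings open, and what remains is an alkyne flanked by two aryl-ether carbinol carbons, one aryl ring carrying iodine and the other boron. The forward step must insert CO before either organopalladium intermediate cyclises or eliminates, and transmetalation must come last.

13 to 12 and 6: the O1–C2 bond is cut at carbon. The forward step is an SN2 etherification with inversion at a benzylic, propargylic carbon. 6 goes back to 4 (C–B bond) and 4 to 3 (C–I bond).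

12 to 11 and 7: the C2–C3 bond between carbinol carbon and alkyne is cut. The forward step is a catalyst-controlled alkynylation, since the existing centre is too remote to help or hinder.

11 to 10, then to 9 and 2: the C–H of the alkyne is traded for C–Si, then O1''–C2'' is cut in the same way as O1–C2. 2 goes back to 1 (C–I bond).

9 to 7 and 8: the C2''–C3'' bond is cut. Both carbinol centres thus come from the same aldehyde and the same catalyst.

## Other disconnections considered

Alternative 1: The cut goes through C3''–C4'' and O1''–C2'', taking the naringenin pyran ring apart into a cationic ortho-quinone methide and a styrene. Forward, aldehyde A2 is turned by an orthoformate and a chiral phosphoric acid into its O-methyl oxocarbenium ion, which adds across the (E)-styryl group of the preformed flavan A3 to give A1.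
- In its favour: strongly polarised cycloadditions of this kind onto electron-rich styrenes are well founded, no metal or CO is needed, and the E geometry translates directly into the trans C2''/C3'' relationship.
- Against it here: A3 must first be made enantioenriched with its own trans centres. The facial choice on the styrene next to C3 has to be won by the catalyst. The 4-methoxy group already in A3 is a benzylic ether that the same acid can ionise. Both C4 and C4'' end at the wrong oxidation level, so two benzylic oxidations follow.
- Comparison: on stereochemistry it is the better plan, because its key step sets C3'' and C2'' whereas the carbonylation sets no stereocentre. On mechanism its key step rests on firmer ground. On step economy the chosen plan is better, since it reaches the ketone oxidation level directly and builds both rings at once.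

Alternative 2: The cut goes through C2–C3 and C2''–C3''. Forward, diketone A5 is converted with (Ipc)2BOTf and an amine base into a bis(Z-enolate) that adds to two molecules of 7 to give A4. Desilylation and two ring closures with inversion at the carbinol carbons would follow.
- In its favour: it is the shortest and most convergent plan, all four stereocentres arise in one operation, and the oxidation level is right from the start. On step economy and on the number of stereocentres set it is better than the chosen plan.
- Against it here: double enolisation of a 1,4-diketone and a second aldol next to a fresh β-hydroxy ketone have no close model. Retro-aldol and dehydration to the chalcone threaten A4, and the two closing etherifications at p-alkoxybenzylic β-hydroxy ketone carbons compete with elimination, which would erase C2 and C2''.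
- Comparison: both plans depend on SN2 etherification at a p-alkoxybenzylic carbon, so they are equal on that point. The chosen plan does it early on robust propargylic alcohols; Alternative 2 does it last on the most fragile intermediate.

Alternative 3: The cut is C3–C4 of the liquiritigenin half. Forward, a chiral triazolium-derived carbene converts the aldehyde of A7 into a Breslow intermediate that adds 6-exo to the enone β-carbon and gives A6.
- In its favour: the intramolecular Stetter reaction to chroman-4-ones is established chemistry and forms the 1,4-dicarbonyl unit at the right oxidation level under mild conditions. On precedent and mechanistic certainty it is clearly better than the chosen key step.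
- Against it here: it makes one ring and one stereocentre only. A7 needs an enantiopure γ-aryloxy enone whose γ-hydrogen is acidic under the basic carbene conditions. The naringenin half still requires an aldol at C3'' that must set two more centres, and a ring closure by substitution of fluoride on an electron-rich arene.
- Comparison: the chosen plan is structurally more ambitious (four bonds, two rings, both halves at once) and should be shorter. Alternative 3 is the safer single step but the longer and more linear route.

Key step: step 9

Remarks on the design: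
- Iodine is placed on the phloroglucinol-derived ring and boron on the resorcinol-derived ring. The opposite placement would put boron between two ortho oxygens, where protodeboronation and slow transmetalation are expected. The four bonds formed and the two rings closed are the same either way.
- The alkenyl–palladium intermediate of step 9 does carry a β-hydrogen (C2–H). Syn elimination to an allene is geometrically unfavourable, and loss of the β-aryloxide is the more serious risk.
- The descriptors change from R (10, 13, 14) to S (11, 15–17) at unchanged geometry, because the neighbouring carbon changes rank against the aryl group. No bond at C2 or C2'' is touched after step 8.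
- Assumption: 1 and 3 are bought as such, and the (R,R)-ProPhenol–zinc catalyst is taken to deliver alkynyl groups to the Re face of aryl aldehydes; if the sense is the reverse, the (S,S)-ligand is used in steps 4 and 7 and nothing else changes.

Step 1
Reactants: 1 3,5-bis(benzyloxy)phenol
Product: 2 3,5-bis(benzyloxy)-2-iodophenol
Conditions: I2 (1.0 equiv), NaHCO3, THF/H2O, 0 °C
Reagents that add atoms: iodine, II
Why: Electrophilic aromatic iodination of the phenoxide; the position ortho to the hydroxyl and para to one benzyloxy group is less crowded than C4 between the two benzyloxy groups, and one equivalent of iodine limits the reaction to mono-substitution.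

Step 2
Reactants: 3 3-(benzyloxy)phenol
Product: 4 5-(benzyloxy)-2-iodophenol
Conditions: I2 (1.0 equiv), NaHCO3, THF/H2O, 0 °C
Reagents that add atoms: iodine, II
Why: Same electrophilic iodination; attack ortho to the hydroxyl and para to the benzyloxy group avoids both positions that adjoin the benzyloxy group.

Step 3
Reactants: 4 5-(benzyloxy)-2-iodophenol; 5 bis(pinacolato)diboron
Product: 6 5-(benzyloxy)-2-(4,4,5,5-tetramethyl-1,3,2-dioxaborolan-2-yl)phenol
Conditions: PdCl2(dppf) (5 mol%), KOAc, 1,4-dioxane, 80 °C
Reagents that add atoms: none
Why: Miyaura borylation of an aryl iodide; acetate is too weak a base to trigger Suzuki coupling of the product, and the arylboronate formed has only one ortho oxygen and is therefore stable.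

Step 4
Reactants: 7 4-(benzyloxy)benzaldehyde; 8 ethynyltrimethylsilane
Product: 9 (1S)-1-[4-(benzyloxy)phenyl]-3-(trimethylsilyl)prop-2-yn-1-ol
Conditions: (R,R)-ProPhenol (10 mol%), Me2Zn, Ph3P=O (20 mol%), toluene, 4 °C; aqueous work-up
Reagents that add atoms: none
Why: Catalytic asymmetric alkynylation of an aryl aldehyde by an alkynylzinc held in the dinuclear zinc–ProPhenol complex; delivery to the Re face gives the S carbinol, which becomes C2'' after inversion in step 5.

Step 5
Reactants: 9 (1S)-1-[4-(benzyloxy)phenyl]-3-(trimethylsilyl)prop-2-yn-1-ol; 2 3,5-bis(benzyloxy)-2-iodophenol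
Product: 10 [(3R)-3-[3,5-bis(benzyloxy)-2-iodophenoxy]-3-[4-(benzyloxy)phenyl]prop-1-yn-1-yl]trimethylsilane
Conditions: PPh3, DIAD, toluene, −20 to 0 °C
Reagents that add atoms: none
Why: Mitsunobu etherification; the acidic ortho-iodophenol displaces the alkoxyphosphonium group by SN2 with inversion, the apolar solvent and low temperature disfavour ionisation of the benzylic centre, and the silyl cap blocks attack at the alkyne terminus.

Step 6
Reactants: 10 [(3R)-3-[3,5-bis(benzyloxy)-2-iodophenoxy]-3-[4-(benzyloxy)phenyl]prop-1-yn-1-yl]trimethylsilane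
Product: 11 1,5-bis(benzyloxy)-3-{[(1S)-1-[4-(benzyloxy)phenyl]prop-2-yn-1-yl]oxy}-2-iodobenzene
Conditions: K2CO3 (cat.), MeOH/THF, 0 °C
Reagents that add atoms: none
Why: Methanolysis of the C(sp)–Si bond with catalytic carbonate; the short exposure at low temperature leaves the propargylic C–H and the ethers untouched.

Step 7
Reactants: 11 1,5-bis(benzyloxy)-3-{[(1S)-1-[4-(benzyloxy)phenyl]prop-2-yn-1-yl]oxy}-2-iodobenzene; 7 4-(benzyloxy)benzaldehyde
Product: 12 (1S,4R)-4-[3,5-bis(benzyloxy)-2-iodophenoxy]-1,4-bis[4-(benzyloxy)phenyl]but-2-yn-1-ol
Conditions: (R,R)-ProPhenol (20 mol%), Me2Zn, Ph3P=O (40 mol%), toluene, 4 °C, excess 7; aqueous work-up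
Reagents that add atoms: none
Why: Same ProPhenol alkynylation with the functionalised alkyne; the existing centre is four atoms away, so the new S carbinol (future C2) is set by the catalyst alone, and the aryl iodide and benzyl ethers are inert to Me2Zn.

Step 8
Reactants: 12 (1S,4R)-4-[3,5-bis(benzyloxy)-2-iodophenoxy]-1,4-bis[4-(benzyloxy)phenyl]but-2-yn-1-ol; 6 5-(benzyloxy)-2-(4,4,5,5-tetramethyl-1,3,2-dioxaborolan-2-yl)phenol
Product: 13 (1R,4R)-1,4-bis[4-(benzyloxy)phenyl]but-2-yne-1,4-diol 1-[5-(benzyloxy)-2-(pinacolboryl)phenyl] 4-[3,5-bis(benzyloxy)-2-iodophenyl] diether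
Conditions: PPh3, DIAD, toluene, −20 to 0 °C
Reagents that add atoms: none
Why: Second Mitsunobu etherification with inversion, which gives C2 the same sense as C2''; the pinacol boronate is inert to the phosphine/azodicarboxylate pair, and the internal alkyne is shielded at both ends against SN2' attack.

Step 9
Reactants: 13 (1R,4R)-1,4-bis[4-(benzyloxy)phenyl]but-2-yne-1,4-diol 1-[5-(benzyloxy)-2-(pinacolboryl)phenyl] 4-[3,5-bis(benzyloxy)-2-iodophenyl] diether
Product: 14 (2R,2''R,Z)-3,3''-didehydro dimer (C3=C3'' ene-dione) pentabenzyl ether: (Z)-7-benzyloxy-3-[5,7-bis(benzyloxy)-2-(4-benzyloxyphenyl)-4-oxochroman-3-ylidene]-2-(4-benzyloxyphenyl)chroman-4-one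
Conditions: Pd(OAc)2 (10 mol%), Xantphos (12 mol%), CO (10 bar), CsF, 1,4-dioxane (0.01 M), 80 °C
Reagents that add atoms: carbon monoxide, [C-]#[O+]
Why: Proposed new method: zerovalent palladium adds to the C–I bond of the phloroglucinol-derived ring, CO inserts to give the aroyl–palladium species (C4a''–C4''), and 6-exo-dig syn-acylpalladation of the alkyne forms C4''–C3'' and closes the naringenin pyranone, leaving an alkenyl–palladium at C3 held by the cis carbonyl oxygen. A second CO insertion gives the acyl–palladium (C3–C4); fluoride-assisted intramolecular transmetalation from the ring A boronate and reductive elimination through a seven-membered palladacycle form C4–C4a and close the liquiritigenin pyranone as a six-membered ring. The closest known reaction types are intramolecular acylpalladation of alkynes by aroyl–palladium species and carbonylative Suzuki–Miyaura coupling; their union in one cascade with two CO units is not established. No stereocentre is created; syn addition places the two carbonyls cis (Z), and the geometry does not matter because the double bond is reduced in step 10. The selectivity needed is CO insertion ahead of 5-exo-dig carbopalladation at the aryl–palladium stage and ahead of β-aryloxide loss at the alkenyl–palladium stage, which CO pressure, the wide-bite-angle ligand and the two ortho oxygens flanking the aryl–palladium bond should favour. Transmetalation must come last, which is helped by keeping boron as a pinacol ester that is activated only by anhydrous fluoride and that can reach palladium only once the acyl–palladium has formed next to it. High dilution suppresses intermolecular coupling, and the weak non-hydroxylic base limits deprotonation at C2–H and C2''–H, whose shift into conjugation would erase a stereocentre.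

Step 10
Reactants: 14 (2R,2''R,Z)-3,3''-didehydro dimer (C3=C3'' ene-dione) pentabenzyl ether
Product: 16 (2S,3R,2''S,3''R)-7,4',5'',7'',4'''-penta-O-benzyl-3,3''-biflavanone, via saturated 1,4-diketone epimers 15 (not isolated)
Conditions: Zn, AcOH/THF, 0 °C to rt; filter, evaporate; then Et3N, CH2Cl2, rt
Reagents that add atoms: none
Why: Zinc in acetic acid reduces ene-diones to 1,4-diketones by electron transfer with immediate C-protonation of the zinc enolate, so no free enolate persists to expel the aryloxide at C2 or C2''. Triethylamine then enolises only C3 and C3'' (C4 and C4'' have no other α-hydrogen), and each ring settles in the 2,3-trans diequatorial form imposed by its fixed aryl group, which makes C3 and C3'' both R.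

Step 11
Reactants: 16 (2S,3R,2''S,3''R)-7,4',5'',7'',4'''-penta-O-benzyl-3,3''-biflavanone
Product: 17 (2S,3R)-3-[(2S,3R)-5,7-dihydroxy-2-(4-hydroxyphenyl)-4-oxochroman-3-yl]-7-hydroxy-2-(4-hydroxyphenyl)chroman-4-one (CNP0138443.1)
Conditions: H2 (1 atm), 10% Pd/C, EtOAc/MeOH, rt
Reagents that add atoms: none
Why: Hydrogenolysis of the five aryl benzyl ethers under neutral conditions that neither enolise C3/C3'' nor open the pyranones; the reaction is stopped at complete debenzylation, before the slower cleavage of the benzylic C2–O1 and C2''–O1'' bonds.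

Compound list

1 | 3,5-bis(benzyloxy)phenol | Oc1cc(OCc2ccccc2)cc(OCc2ccccc2)c1 | starting material
2 | 3,5-bis(benzyloxy)-2-iodophenol | Oc1cc(OCc2ccccc2)cc(OCc2ccccc2)c1I | intermediate
3 | 3-(benzyloxy)phenol | Oc1cccc(OCc2ccccc2)c1 | starting material
4 | 5-(benzyloxy)-2-iodophenol | Oc1cc(OCc2ccccc2)ccc1I | intermediate
5 | bis(pinacolato)diboron | CC1(C)OB(OC1(C)C)B1OC(C)(C)C(C)(C)O1 | starting material
6 | 5-(benzyloxy)-2-(4,4,5,5-tetramethyl-1,3,2-dioxaborolan-2-yl)phenol | Oc1cc(OCc2ccccc2)ccc1B1OC(C)(C)C(C)(C)O1 | intermediate
7 | 4-(benzyloxy)benzaldehyde | O=Cc1ccc(OCc2ccccc2)cc1 | starting material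
8 | ethynyltrimethylsilane | C#C[Si](C)(C)C | starting material
9 | (1S)-1-[4-(benzyloxy)phenyl]-3-(trimethylsilyl)prop-2-yn-1-ol | O[C@@H](c1ccc(OCc2ccccc2)cc1)C#C[Si](C)(C)C | intermediate
10 | [(3R)-3-[3,5-bis(benzyloxy)-2-iodophenoxy]-3-[4-(benzyloxy)phenyl]prop-1-yn-1-yl]trimethylsilane | C[Si](C)(C)C#C[C@H](Oc1cc(OCc2ccccc2)cc(OCc2ccccc2)c1I)c1ccc(OCc2ccccc2)cc1 | intermediate
11 | 1,5-bis(benzyloxy)-3-{[(1S)-1-[4-(benzyloxy)phenyl]prop-2-yn-1-yl]oxy}-2-iodobenzene | C#C[C@H](Oc1cc(OCc2ccccc2)cc(OCc2ccccc2)c1I)c1ccc(OCc2ccccc2)cc1 | intermediate
12 | (1S,4R)-4-[3,5-bis(benzyloxy)-2-iodophenoxy]-1,4-bis[4-(benzyloxy)phenyl]but-2-yn-1-ol | O[C@@H](c1ccc(OCc2ccccc2)cc1)C#C[C@H](Oc1cc(OCc2ccccc2)cc(OCc2ccccc2)c1I)c1ccc(OCc2ccccc2)cc1 | intermediate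
13 | (1R,4R)-1,4-bis[4-(benzyloxy)phenyl]but-2-yne-1,4-diol 1-[5-(benzyloxy)-2-(pinacolboryl)phenyl] 4-[3,5-bis(benzyloxy)-2-iodophenyl] diether | CC1(C)OB(OC1(C)C)c1ccc(OCc2ccccc2)cc1O[C@H](c1ccc(OCc2ccccc2)cc1)C#C[C@H](Oc1cc(OCc2ccccc2)cc(OCc2ccccc2)c1I)c1ccc(OCc2ccccc2)cc1 | intermediate
14 | (2R,2''R,Z)-3,3''-didehydro dimer (C3=C3'' ene-dione) pentabenzyl ether | O=C1c2ccc(OCc3ccccc3)cc2O[C@H](c2ccc(OCc3ccccc3)cc2)/C1=C1/C(=O)c2c(OCc3ccccc3)cc(OCc3ccccc3)cc2O[C@@H]1c1ccc(OCc2ccccc2)cc1 | intermediate
15 | (2S,2''S)-7,4',5'',7'',4'''-penta-O-benzyl-3,3''-biflavanone, mixture of epimers at C3 and C3'' | O=C1c2ccc(OCc3ccccc3)cc2O[C@H](c2ccc(OCc3ccccc3)cc2)C1C1C(=O)c2c(OCc3ccccc3)cc(OCc3ccccc3)cc2O[C@@H]1c1ccc(OCc2ccccc2)cc1 | intermediate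
16 | (2S,3R,2''S,3''R)-7,4',5'',7'',4'''-penta-O-benzyl-3,3''-biflavanone | O=C1c2ccc(OCc3ccccc3)cc2O[C@H](c2ccc(OCc3ccccc3)cc2)[C@H]1[C@H]1C(=O)c2c(OCc3ccccc3)cc(OCc3ccccc3)cc2O[C@@H]1c1ccc(OCc2ccccc2)cc1 | intermediate
17 | (2S,3R)-3-[(2S,3R)-5,7-dihydroxy-2-(4-hydroxyphenyl)-4-oxochroman-3-yl]-7-hydroxy-2-(4-hydroxyphenyl)chroman-4-one | O=C1c2ccc(O)cc2O[C@H](c2ccc(O)cc2)[C@H]1[C@H]1C(=O)c2c(O)cc(O)cc2O[C@@H]1c1ccc(O)cc1 | target

Total step count: 11. Longest linear sequence: 8 steps (steps 4 to 11, from 7 to 17).

Least certain steps

Step 9 (key step). Four processes could divert it: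
- 5-exo-dig carbopalladation by the aryl–palladium species before CO is taken up;
- β-aryloxide elimination from the alkenyl–palladium intermediate to an allene before the second CO insertion;
- base-induced 1,3-shift of C2–H or C2''–H into conjugation with the ene-dione, which would aromatise one pyranone and erase a stereocentre;
- intermolecular Suzuki-type coupling.

All four are competitions between a desired insertion and a faster unimolecular or base-driven side path, and there is no direct model for the whole cascade. The fallback sets out from 12 and uses known reaction types only. Mitsunobu etherification of 12 with the plain iodophenol 4 gives the bis(aryl iodide) 1,5-bis(benzyloxy)-3-{[(1R,4R)-4-[5-(benzyloxy)-2-iodophenoxy]-1,4-bis[4-(benzyloxy)phenyl]but-2-yn-1-yl]oxy}-2-iodobenzene F1. Syn-diboration of the alkyne with 5 under Pt(PPh3)4 catalysis gives the (Z)-2,3-bis(pinacolboryl)but-2-ene analogue F2. Two intramolecular carbonylative Suzuki–Miyaura couplings of the aryl iodides with the alkenylboronates (Pd(OAc)2, Xantphos, CO, CsF) then close both pyranones and return to the route at 14. Each C–C bond is then made by an established aryl iodide/alkenylboronate carbonylative coupling, and no alkenyl–palladium intermediate with a β-aryloxide is involved.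

Step 10. The most likely failure is expulsion of the aryloxide from an enolate at C3 or C3'' (retro-oxa-Michael ring opening), during the zinc reduction or during the amine equilibration, followed by reclosure with loss of configuration at C2 or C2''. The second concern is slow or incomplete equilibration of the crowded centres. The fallback sets out from 14 and avoids enolates in both operations. Hydrogenation over Pd/C poisoned with ethylenediamine, which spares aryl benzyl ethers, adds hydrogen syn to the double bond and gives 15 as the syn-addition diastereomers. Equilibration through the enol with catalytic TsOH in CHCl3 then returns to the route at 16.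

Step 8. The alkoxyphosphonium intermediate may partly ionise at the p-benzyloxyphenyl propargylic carbon, which would erode the configuration at C2, and the ortho-boryl phenol may react sluggishly. Step 5 shares the first risk. The fallback sets out from 7 and reverses the order of assembly.
- Addition of ethynylmagnesium bromide to 7 gives racemic 1-[4-(benzyloxy)phenyl]prop-2-yn-1-ol F3, and acetylation gives its acetate F4.
- Enantioselective propargylic etherification of F4 with 6 (CuOTf·0.5C6H6, a chiral pybox ligand, iPr2NEt) proceeds through a copper allenylidene, so the cation-stabilising aryl group helps instead of harming. It gives 2-[4-(benzyloxy)-2-{[(1S)-1-[4-(benzyloxy)phenyl]prop-2-yn-1-yl]oxy}phenyl]-4,4,5,5-tetramethyl-1,3,2-dioxaborolane F5.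
- ProPhenol alkynylation of 7 with F5 gives (1S,4R)-4-[5-(benzyloxy)-2-(pinacolboryl)phenoxy]-1,4-bis[4-(benzyloxy)phenyl]but-2-yn-1-ol F6.
- Mitsunobu etherification of F6 with the simple iodophenol 2 returns to the route at 13.

The same copper-catalysed etherification of F4 with 2 would give 11 directly and could replace steps 4 to 6 if step 5 shows the same erosion. The final Mitsunobu of this fallback keeps the ionisation risk.

Step 1. Iodination may occur in part at C4 between the two benzyloxy groups, or twice, because all free ring positions of 1 are strongly activated. The fallback sets out from 1 and fixes the position by directed metalation. Protection with MOMCl and iPr2NEt gives 1,3-bis(benzyloxy)-5-(methoxymethoxy)benzene F7. Lithiation ortho to the methoxymethoxy group with nBuLi in THF at −78 °C and quenching with iodine gives 1,5-bis(benzyloxy)-2-iodo-3-(methoxymethoxy)benzene F8. Removal of the acetal with HCl in MeOH returns to the route at 2.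

## Further compounds

F1 | step 9 | 1,5-bis(benzyloxy)-3-{[(1R,4R)-4-[5-(benzyloxy)-2-iodophenoxy]-1,4-bis[4-(benzyloxy)phenyl]but-2-yn-1-yl]oxy}-2-iodobenzene | Ic1ccc(OCc2ccccc2)cc1O[C@H](c1ccc(OCc2ccccc2)cc1)C#C[C@H](Oc1cc(OCc2ccccc2)cc(OCc2ccccc2)c1I)c1ccc(OCc2ccccc2)cc1
F2 | step 9 | (Z)-2,3-bis(pinacolboryl)but-2-ene analogue of F1 (boryl groups cis, C1 and C4 arranged as in F1) | Ic1ccc(OCc2ccccc2)cc1O[C@H](c1ccc(OCc2ccccc2)cc1)/C(B1OC(C)(C)C(C)(C)O1)=C(/B1OC(C)(C)C(C)(C)O1)[C@H](Oc1cc(OCc2ccccc2)cc(OCc2ccccc2)c1I)c1ccc(OCc2ccccc2)cc1
F0 | step 10 | none | none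
F3 | step 8 | racemic 1-[4-(benzyloxy)phenyl]prop-2-yn-1-ol | OC(C#C)c1ccc(OCc2ccccc2)cc1
F4 | step 8 | racemic 1-[4-(benzyloxy)phenyl]prop-2-yn-1-yl acetate | CC(=O)OC(C#C)c1ccc(OCc2ccccc2)cc1
F5 | step 8 | 2-[4-(benzyloxy)-2-{[(1S)-1-[4-(benzyloxy)phenyl]prop-2-yn-1-yl]oxy}phenyl]-4,4,5,5-tetramethyl-1,3,2-dioxaborolane | C#C[C@H](Oc1cc(OCc2ccccc2)ccc1B1OC(C)(C)C(C)(C)O1)c1ccc(OCc2ccccc2)cc1
F6 | step 8 | (1S,4R)-4-[5-(benzyloxy)-2-(pinacolboryl)phenoxy]-1,4-bis[4-(benzyloxy)phenyl]but-2-yn-1-ol | O[C@@H](c1ccc(OCc2ccccc2)cc1)C#C[C@H](Oc1cc(OCc2ccccc2)ccc1B1OC(C)(C)C(C)(C)O1)c1ccc(OCc2ccccc2)cc1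
F7 | step 1 | 1,3-bis(benzyloxy)-5-(methoxymethoxy)benzene | COCOc1cc(OCc2ccccc2)cc(OCc2ccccc2)c1
F8 | step 1 | 1,5-bis(benzyloxy)-2-iodo-3-(methoxymethoxy)benzene | COCOc1cc(OCc2ccccc2)cc(OCc2ccccc2)c1I
A1 | alternative 1 | 3,3''-linked bis(4-methoxyflavan) pentabenzyl ether, C2, C3, C3'' and C2'' as in the target, C4 and C4'' epimers | COC1c2ccc(OCc3ccccc3)cc2O[C@H](c2ccc(OCc3ccccc3)cc2)[C@H]1[C@H]1C(OC)c2c(OCc3ccccc3)cc(OCc3ccccc3)cc2O[C@@H]1c1ccc(OCc2ccccc2)cc1
A2 | alternative 1 | 2,4-bis(benzyloxy)-6-hydroxybenzaldehyde | O=Cc1c(O)cc(OCc2ccccc2)cc1OCc1ccccc1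
A3 | alternative 1 | 7-benzyloxy-2-(4-benzyloxyphenyl)-3-[(E)-2-(4-benzyloxyphenyl)ethenyl]-4-methoxychromane, C2 and C3 as in the target, C4 epimers | COC1c2ccc(OCc3ccccc3)cc2O[C@H](c2ccc(OCc3ccccc3)cc2)[C@H]1/C=C/c1ccc(OCc2ccccc2)cc1
A4 | alternative 2 | (2R,3R)-2,3-bis[(R)-(4-benzyloxyphenyl)(hydroxy)methyl]-1-[4-benzyloxy-2-(tert-butyldimethylsilyloxy)phenyl]-4-[2,4-bis(benzyloxy)-6-(tert-butyldimethylsilyloxy)phenyl]butane-1,4-dione | O=C(c1ccc(OCc2ccccc2)cc1O[Si](C)(C)C(C)(C)C)[C@@H]([C@@H](O)c1ccc(OCc2ccccc2)cc1)[C@H]([C@@H](O)c1ccc(OCc2ccccc2)cc1)C(=O)c1c(O[Si](C)(C)C(C)(C)C)cc(OCc2ccccc2)cc1OCc1ccccc1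
A5 | alternative 2 | 1-[4-benzyloxy-2-(tert-butyldimethylsilyloxy)phenyl]-4-[2,4-bis(benzyloxy)-6-(tert-butyldimethylsilyloxy)phenyl]butane-1,4-dione | O=C(CCC(=O)c1c(O[Si](C)(C)C(C)(C)C)cc(OCc2ccccc2)cc1OCc1ccccc1)c1ccc(OCc2ccccc2)cc1O[Si](C)(C)C(C)(C)C
A6 | alternative 3 | (2S,3R)-7-benzyloxy-2-(4-benzyloxyphenyl)-3-[2-(2,4-bis(benzyloxy)-6-fluorophenyl)-2-oxoethyl]chroman-4-one | O=C1c2ccc(OCc3ccccc3)cc2O[C@H](c2ccc(OCc3ccccc3)cc2)[C@H]1CC(=O)c1c(F)cc(OCc2ccccc2)cc1OCc1ccccc1
A7 | alternative 3 | 4-(benzyloxy)-2-{[(1S,2E)-1-[4-(benzyloxy)phenyl]-4-[2,4-bis(benzyloxy)-6-fluorophenyl]-4-oxobut-2-en-1-yl]oxy}benzaldehyde | O=Cc1ccc(OCc2ccccc2)cc1O[C@H](c1ccc(OCc2ccccc2)cc1)/C=C/C(=O)c1c(F)cc(OCc2ccccc2)cc1OCc1ccccc1
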